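Readings and results were computed with made-up constants; scatter was added.

The constants of the suspected steps G + J → D, G → J and G → Z were unknown to me, but dividing the rate of G → J by that of G → Z cancels both G and time. Each D also holds one J that was made, so where G reads zero, J + 0.5D = rZ, with r the constant of G → J over that of G → Z, and with D counted in G as what J and Z leave missing.

| flask | G | remark | time |
|---|---|---|---|
| Saturday's | 10 mM | run made earlier |  |
| Friday's | 15 mM | run made earlier |  |
| flask | 20 mM |  | 15 d |

| run | time / d | J / % | Z / % | G / % |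
|---|---|---|---|---|
| Saturday's | 3.00 | 56.3 | 30.7 | 0 |
| Saturday's | 6.00 | 56.4 | 31.2 | 0 |
| Saturday's | 10.0 | 56.2 | 31.1 | 1.3 |
| Saturday's | 12.0 | 56.0 | 30.8 | 0.9 |
| Saturday's | 15.0 | 56.6 | 29.9 | 0.1 |
| Saturday's | 20.0 | 55.9 | 31.0 | 0 |
| Friday's | 3.00 | 52.6 | 29.5 | 0 |
| Friday's | 6.00 | 52.5 | 29.3 | 0 |
| Friday's | 10.0 | 52.3 | 30.3 | 0 |
| Friday's | 12.0 | 52.6 | 30.7 | 0.5 |
| Friday's | 15.0 | 51.6 | 31.1 | 0.1 |
| Friday's | 20.0 | 52.4 | 29.2 | 0.3 |

(each reading ± 0.5 percentage points)

- a species is counted by the G in it: one D counts as two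
- on the list of suspects stand: G + J -> D; G -> J; G -> Z

* amount of J at 15 d, in percent of the G charged
* amount of Z at 15 d, in percent of the G charged

G read 0% in Saturday's run and 0% in Friday's at 3.00 d, so I treated 15 d in the new flask as a plateau. The means of the readings gave r = 2.04 on Saturday's run and 2.04 on Friday's, so I carried 2.04 as r, the selectivity factor of G → J over G → Z. The forecast, noting that “both runs give r ≈ 2.04”, gave J 48.5% and Z 29.2%.

The flask gave J 48.9% and Z 29.2%, which read as r = 2.05.

    G + J → D (k = 2.80 /M/h)
    G → J (k = 0.0800 /h)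
    G → Z (k = 0.0390 /h)

In this flask, J was held down by G + J → D and G → Z acting together: with the first struck out J stood at 67.2%, and with the second at 61.8%. In the neighbour charged with 80 mM of G, r turns Z of 24.9% into J of 26.5%, and the computed J there is 27.2%.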